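**Assumptions (one line):** compound 2 is the commercial ethylene ketal of 5‑chloropentan‑2‑one (7 non‑H atoms without the protecting group) and 4‑methylpent‑4‑enal is bought as a catalogue aldehyde. Locants used: C1 ester C=O, C2 CHMe, C3 and C6 ring carbons, C7–C8 CH2CH2, C9 ketone, C10 CMe2, C14 methyl ketone.

## Retrosynthetic overview

1. Target 11 ⇐ dioxane acid 10 (esterification, ketal removal). The 1,2‑dioxane is the only ring and is closed last.
2. Ring closure: O–C3 by invertive 6‑exo‑tet opening of a cis‑β‑lactone by the C6 peroxide anion; C6–O by Co–H hydrogen‑atom transfer/O2 trapping at the C6 alkene.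
3. Key disconnection C7–C8: the acylmethyl radical from chloromethyl ketone 4 adds to the isobutenyl terminus of lactone 7 (radical fragment union that also places the alkene at C6).
4. Lactone 7 ⇐ 4‑methylpent‑4‑enal + propanoyl chloride (catalytic asymmetric ketene–aldehyde [2+2]; fixes C2 and C3).
5. Ketone 4 ⇐ methyl isobutyrate + chloro‑ketal 2 + ICH2Cl.

## Route

**Step 1**
Reactants: 1, methyl 2‑methylpropanoate; 2, 2‑(3‑chloropropyl)‑2‑methyl‑1,3‑dioxolane
Product: 3, methyl 2,2‑dimethyl‑5‑(2‑methyl‑1,3‑dioxolan‑2‑yl)pentanoate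
Conditions: LDA, THF, −78 °C; then 2, NaI (cat.), DMPU, −78 °C → rt
Reagents that add atoms: none
Why: Ester‑enolate SN2 alkylation (in‑situ Finkelstein); the isobutyrate enolate has a single alkylation site and creates the C10 quaternary carbon, the ketal is inert to base, no stereocentre.

**Step 2**
Reactants: 3
Product: 4, 1‑chloro‑3,3‑dimethyl‑6‑(2‑methyl‑1,3‑dioxolan‑2‑yl)hexan‑2‑one
Conditions: ICH2Cl, MeLi·LiBr, THF, −78 °C; AcOH quench at −78 °C
Reagents that add atoms: chloroiodomethane, ClCI
Why: Halomethyl‑ketone synthesis from an ester with chloromethyllithium (carbenoid acylation); the tetrahedral alkoxide is stable at −78 °C so only one addition occurs, and the buffered quench spares the ketal; no stereocentre.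

**Step 3**
Reactants: 5, 4‑methylpent‑4‑enal; 6, propanoyl chloride
Product: 7, (3S,4R)‑3‑methyl‑4‑(3‑methylbut‑3‑en‑1‑yl)oxetan‑2‑one (cis‑β‑lactone)
Conditions: O‑TMS‑quinidine (10 mol %), LiI, i‑Pr2NEt, CH2Cl2/Et2O, −78 °C
Reagents that add atoms: none
Why: Catalytic asymmetric acyl halide–aldehyde cyclocondensation (cinchona ammonium enolate of methylketene adds to the Li‑activated aldehyde, formal [2+2]) gives the cis lactone (typically >95:5 dr, ≥95 % ee), setting C2 (S, final) and C3 (R, inverted in step 6); my assignment of TMS‑quinidine to this enantiomer is from memory and must be confirmed on 7, with O‑TMS‑quinine used instead if the sense is opposite.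

**Step 4 (key step)**
Reactants: 4; 7 (2 equiv, excess recovered)
Product: 8, (3S,4R)‑4‑[7,7‑dimethyl‑3‑methylidene‑10‑(2‑methyl‑1,3‑dioxolan‑2‑yl)‑6‑oxodecyl]‑3‑methyloxetan‑2‑one (major exo‑methylene isomer; minor C5=C6 and C6=C7 trisubstituted isomers are carried along)
Conditions: fac‑Ir(ppy)3 (1 mol %), Co(dmgH)2(py)Cl (5 mol %), 2,6‑lutidine, MeCN, blue LEDs, rt
Reagents that add atoms: none
Why: Proposed new method: photoreduction of the α‑chloroketone (or photolysis of its Co(III)–alkyl) gives the electrophilic acylmethyl radical, which adds polarity‑matched to the terminal CH2 of the 1,1‑dialkyl alkene to form C7–C8; the tertiary C6 radical is then dehydrogenated by Co(II) (β‑H abstraction, no carbocation, so no O‑cyclisation to a dihydrofuran) and lutidine closes the redox‑neutral cycle. All alkene regioisomers give the same C6 radical in step 5, and the lactone stereocentres are untouched. Closest known reaction types: photoredox/cobaloxime Heck‑type alkylation and desaturation, Mn(OAc)3/Cu(OAc)2 ketone–alkene coupling, and xanthate‑transfer additions of α‑keto radicals.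

**Step 5**
Reactants: 8 (isomer mixture)
Product: 9, (3S,4R)‑3‑methyl‑4‑[3,7,7‑trimethyl‑10‑(2‑methyl‑1,3‑dioxolan‑2‑yl)‑6‑oxo‑3‑(triethylsilylperoxy)decyl]oxetan‑2‑one, about 1:1 at the peroxy carbon (C6)
Conditions: Co(thd)2 (10 mol %), O2 (1 atm), Et3SiH, DCE, rt
Reagents that add atoms: dioxygen, O=O; triethylsilane, CC[SiH](CC)CC
Why: Isayama–Mukaiyama hydroperoxysilylation: Co–H hydrogen‑atom transfer to each alkene isomer gives the same tertiary C6 radical, which is trapped by O2 and silylated (Markovnikov); the planar radical gives C6 with no control (about 1:1, separated after step 7), and lactone, ketone and ketal are inert.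

**Step 6**
Reactants: 9
Product: 10, (2S)‑2‑[(3S,6RS)‑6‑[4,4‑dimethyl‑7‑(2‑methyl‑1,3‑dioxolan‑2‑yl)‑3‑oxoheptyl]‑6‑methyl‑1,2‑dioxan‑3‑yl]propanoic acid (C6 epimers about 1:1)
Conditions: TBAF (1.05 equiv), THF (0.01 M), −20 °C → rt; pH 4 buffer work‑up
Reagents that add atoms: none
Why: Proposed new method: fluoride unmasks the tertiary peroxide anion (in equilibrium with its hemiketal on the hindered C9 ketone), which attacks the lactone C–O carbon from the backside in a 6‑exo‑tet SN2 alkyl–oxygen cleavage (acyl attack would need an 8‑membered ring). This inverts C3 to S, leaves C2 untouched and gives the 2,3‑anti acid directly; both C6 epimers cyclise. Closest known reaction types: SN2 alkyl–O opening of β‑lactones by azide, thiolate and carboxylate with inversion, and intramolecular hydroperoxide alkylations/oxetane openings to 1,2‑dioxanes.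

**Step 7**
Reactants: 10
Product: 11, methyl (2S)‑2‑[(3S,6R)‑6‑(4,4‑dimethyl‑3,8‑dioxononyl)‑6‑methyl‑1,2‑dioxan‑3‑yl]propanoate (Diacarperoxide B)
Conditions: AcCl (generates HCl), MeOH, 0 °C → rt; then H2O; preparative HPLC to remove the 6S epimer
Reagents that add atoms: methanol, CO; water, O
Why: Fischer esterification with acetal exchange/hydrolysis; acid rather than base is used so the β‑peroxy ester cannot undergo retro‑oxa‑Michael or epimerise at C2/C3, and dialkyl peroxides tolerate dilute acid; no stereocentre is formed, and the (6R) diastereomer is isolated here.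

## Compound list

1 | methyl 2‑methylpropanoate | COC(=O)C(C)C | starting material
2 | 2‑(3‑chloropropyl)‑2‑methyl‑1,3‑dioxolane | CC1(CCCCl)OCCO1 | starting material
3 | methyl 2,2‑dimethyl‑5‑(2‑methyl‑1,3‑dioxolan‑2‑yl)pentanoate | COC(=O)C(C)(C)CCCC1(C)OCCO1 | intermediate
4 | 1‑chloro‑3,3‑dimethyl‑6‑(2‑methyl‑1,3‑dioxolan‑2‑yl)hexan‑2‑one | ClCC(=O)C(C)(C)CCCC1(C)OCCO1 | intermediate
5 | 4‑methylpent‑4‑enal | CC(=C)CCC=O | starting material
6 | propanoyl chloride | CCC(=O)Cl | starting material
7 | (3S,4R)‑3‑methyl‑4‑(3‑methylbut‑3‑en‑1‑yl)oxetan‑2‑one | O=C1[C@@H](C)[C@@H](CCC(C)=C)O1 | intermediate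
8 | (3S,4R)‑4‑[7,7‑dimethyl‑3‑methylidene‑10‑(2‑methyl‑1,3‑dioxolan‑2‑yl)‑6‑oxodecyl]‑3‑methyloxetan‑2‑one (major isomer) | O=C1[C@@H](C)[C@@H](CCC(=C)CCC(=O)C(C)(C)CCCC2(C)OCCO2)O1 | intermediate
9 | (3S,4R)‑3‑methyl‑4‑[3,7,7‑trimethyl‑10‑(2‑methyl‑1,3‑dioxolan‑2‑yl)‑6‑oxo‑3‑(triethylsilylperoxy)decyl]oxetan‑2‑one (C6 epimers) | O=C1[C@@H](C)[C@@H](CCC(C)(OO[Si](CC)(CC)CC)CCC(=O)C(C)(C)CCCC2(C)OCCO2)O1 | intermediate
10 | (2S)‑2‑[(3S,6RS)‑6‑[4,4‑dimethyl‑7‑(2‑methyl‑1,3‑dioxolan‑2‑yl)‑3‑oxoheptyl]‑6‑methyl‑1,2‑dioxan‑3‑yl]propanoic acid | OC(=O)[C@@H](C)[C@@H]1CCC(C)(CCC(=O)C(C)(C)CCCC2(C)OCCO2)OO1 | intermediate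
11 | methyl (2S)‑2‑[(3S,6R)‑6‑(4,4‑dimethyl‑3,8‑dioxononyl)‑6‑methyl‑1,2‑dioxan‑3‑yl]propanoate | COC(=O)[C@@H](C)[C@@H]1CC[C@](C)(CCC(=O)C(C)(C)CCCC(C)=O)OO1 | target

## Step count and risks

Total steps: 7. Longest linear sequence: 6 (steps 1, 2, 4, 5, 6, 7).

Steps most likely to fail, each with a fallback that changes the approach:

1. **Step 4 (radical C7–C8 union).** Risks are double alkylation of the product alkene, simple reduction of the acylmethyl radical, and Co(I) side reactions with the lactone. Fallback: make the bond ionically before the lactone exists. Convert 3 to the methyl ketone, allylate its kinetic enolate with 3‑chloro‑2‑(chloromethyl)prop‑1‑ene, extend the second allylic chloride with (1,3‑dioxolan‑2‑ylmethyl)magnesium bromide/Cu(I), unmask the aldehyde, then run the step 3 cyclocondensation (about 3 extra steps).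
2. **Step 6 (peroxide‑anion opening of the β‑lactone).** Risks are acyl attack or hydrolysis, and slow SN2 at the secondary carbon. Fallback: replace the lactone by an (E)‑2‑methyl‑enoyl oxazolidinone built from the same aldehyde and close the ring by base‑mediated intramolecular oxa‑Michael addition of the C6 hydroperoxide. Diastereomers are separated on the auxiliary, followed by Lewis‑acid methanolysis.
3. **Step 5 (C6 formed about 1:1; isolation depends on HPLC at step 7).** Fallback: build the C6–OO centre ionically and stereospecifically. Open an enantiopure 2,2‑disubstituted C6 epoxide (from asymmetric epoxidation of the corresponding allylic alcohol) with H2O2 under Mo catalysis, which proceeds with inversion, then carry the tertiary hydroperoxide into the same lactone‑opening ring closure (longer but C6‑controlled).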